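**Retrosynthetic overview**
1. Feature: in the benzo ring of the benzofuran only C4 and C5 carry hydrogen. C3a (carbon), C7a (O1), C7 (prenyl) and C6 (OMe) are contiguous, a 2-alkylresorcinol with one further ortho carbon. A vinylketene plus 1-alkoxyalkyne annulation delivers this pattern with no regiochemical choice.
2. Endgame: 3-CHO ⇒ 3-CO2Me. The furan ring (C2–C3, then O1–C2) ⇒ ester of the C7a phenol with 2,4-bis(silyloxy)benzoic acid, by enolate O→C acyl transfer and cyclodehydration.
3. Key disconnection: benzo ring ⇒ alkenyl diazomethyl ketone 5 + ynol ether 9. C4–C5 forms in the photo-Wolff shift, C5–C6 and C7–C7a in the [2+2], and C3a–C7a in the 6π closure.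
4. The C3a arm (future C3 and CHO carbon) passes through the annulation as CH2CH2OTBS and is raised to CH2CO2Me afterwards.
5. Ring order: the resorcinol ring is bought, the benzo ring forms in step 4, and the furan ring in steps 11–12.

Key step: step 4

Remark 1: the target has no stereocentre and no stereogenic double bond, so no enantiomer has to be chosen. The E-alkene of 3 and 5 is consumed in the arene.

Remark 2: the arm is not carried as CH2CO2Me through the diazoketone stage.
- In MeO2C–CH2–CH=CH–C(O)CHN2 the CH2 is a doubly activated, glutaconate-type methylene. It would be deprotonated before the α′-position.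
- That methylene would itself accept a diazo group.
- It would also let the alkene drift out of conjugation with the diazoketone.
- Activated glutaconic half-esters close to 2-pyranones, and diazomethane adds as a dipole to conjugated acyl derivatives.
- The silyl ether arm has none of these liabilities, and steps 8–10 restore the ester.

Abbreviations: TBS = tert-butyldimethylsilyl; prenyl = 3-methylbut-2-en-1-yl.

**Step 1**
Reactants: 1 3-(tert-butyldimethylsilyloxy)propanal; 2 1-(triphenylphosphoranylidene)propan-2-one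
Product: 3 (E)-6-(tert-butyldimethylsilyloxy)hex-3-en-2-one
Conditions: CH2Cl2, rt → 40 °C
Reagents that add atoms: none
Why: Wittig olefination with a ketone-stabilised ylide is reliably E-selective with unbranched aldehydes and needs no added base, so the β-silyloxy aldehyde should not eliminate.

**Step 2**
Reactants: 3 (E)-6-(tert-butyldimethylsilyloxy)hex-3-en-2-one
Product: 5 (E)-6-(tert-butyldimethylsilyloxy)-1-diazohex-3-en-2-one, via trifluoroacetyl diketone 4 (not isolated)
Conditions: LiHMDS (1.1 equiv), THF, –78 °C; CF3CO2CH2CF3 (1.2 equiv), –78 °C; brief cold 5% HCl wash; then MsN3 (1.5 equiv), Et3N (1.5 equiv), H2O (1 equiv), MeCN, rt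
Reagents that add atoms: methanesulfonyl azide CS(=O)(=O)N=[N+]=[N-] (the N2 unit of 5); 2,2,2-trifluoroethyl trifluoroacetate O=C(OCC(F)(F)F)C(F)(F)F (the CF3CO group of 4 only)
Why: In this detrifluoroacetylative diazo transfer the amide base removes the kinetic α′-methyl proton of the enone, trifluoroacetylation activates that carbon for diazo transfer, and the CF3CO group leaves on the sulfonamide nitrogen, which is the standard diazomethane-free access to α,β-unsaturated diazomethyl ketones.

**Step 3**
Reactants: 6 chloroacetaldehyde dimethyl acetal; 7 prenyl bromide (1-bromo-3-methylbut-2-ene)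
Product: 9 1-methoxy-5-methylhex-4-en-1-yne, via sodium methoxyacetylide 8 (not isolated)
Conditions: 6 (1.05 equiv), NaNH2 (3.0 equiv), NH3(l), –33 °C; 7 (0.9 equiv), –33 °C; NH4Cl, pentane extraction, distillation under reduced pressure
Reagents that add atoms: sodium amide [NH2-].[Na+] (the sodium of 8 only)
Why: Twofold β-elimination (MeOH, then HCl) of the chloroacetal followed by SN2 alkylation of the alkoxyacetylide in liquid ammonia is the classical route to 1-alkoxy-1-alkynes; the primary allylic bromide should react at its unhindered carbon, and keeping the amide limiting leaves no base strong enough to isomerise the skipped enyne.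

**Step 4**
Reactants: 5 (E)-6-(tert-butyldimethylsilyloxy)-1-diazohex-3-en-2-one; 9 1-methoxy-5-methylhex-4-en-1-yne
Product: 14 6-[2-(tert-butyldimethylsilyloxy)ethyl]-3-methoxy-2-prenylphenol, via vinylketene 10 (not isolated), via 4-alkenylcyclobutenone 11 (not isolated), via dienylketene 12 (not isolated), via cyclohexa-2,4-dienone 13 (not isolated)
Conditions: 9 (1.5 equiv), ClCH2CH2Cl (0.2 M, degassed, Ar), hν 254 nm (low-pressure Hg, quartz), rt until 5 is consumed; then 80 °C
Reagents that add atoms: none
Why: Irradiation expels N2 from 5 and the alkenyl group shifts to the former diazo carbon (photo-Wolff rearrangement, forms C4–C5), giving vinylketene 10 at low stationary concentration. The nucleophilic, prenyl-bearing alkyne carbon of 9 bonds to the ketene carbonyl carbon and the methoxy-bearing carbon bonds to the ketene α-carbon ([2+2] cycloaddition, forms C7–C7a and C5–C6), giving 11. Light or the 80 °C stage opens 11 by 4π-electrocyclic cleavage of its C(=O)–C(sp3) bond to dienylketene 12, and the benzene ring closes by 6π-electrocyclisation (forms C3a–C7a) to dienone 13, which tautomerises to phenol 14. This is the Danheiser benzannulation in its diazoketone form, known for α,β-unsaturated diazoketones with alkoxy- and siloxyalkynes. The sp3 centres of 11 and 13 are transient, racemic and erased on aromatisation, so no stereocentre has to be controlled. The step needs one regiochemistry (OH, prenyl and OMe contiguous) and attack on the alkyne rather than the prenyl alkene; both follow from the strong polarisation of the oxygen-substituted alkyne, and the silyl ether arm offers neither an O–H nor an acidic C–H to quench the ketene.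

**Step 5**
Reactants: 15 2,4-dihydroxybenzoic acid
Product: 16 tert-butyldimethylsilyl 2,4-bis(tert-butyldimethylsilyloxy)benzoate
Conditions: TBSCl (3.6 equiv), imidazole (7 equiv), DMF, rt → 45 °C
Reagents that add atoms: tert-butyldimethylsilyl chloride CC(C)(C)[Si](C)(C)Cl
Why: Imidazole-promoted silylation with excess reagent should cap the acid and both phenols, the hydrogen-bonded 2-OH reacting last once the carboxyl group is silylated.

**Step 6**
Reactants: 16 tert-butyldimethylsilyl 2,4-bis(tert-butyldimethylsilyloxy)benzoate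
Product: 17 2,4-bis(tert-butyldimethylsilyloxy)benzoyl chloride
Conditions: (COCl)2 (1.2 equiv), DMF (cat.), CH2Cl2, 0 °C → rt; volatiles including TBSCl removed under high vacuum, used crude
Reagents that add atoms: oxalyl chloride O=C(Cl)C(=O)Cl
Why: Exchange of a silyl ester for the acid chloride with the catalytic Vilsmeier reagent runs under neutral conditions and liberates no HCl, so the aryl silyl ethers should survive.

**Step 7**
Reactants: 14 6-[2-(tert-butyldimethylsilyloxy)ethyl]-3-methoxy-2-prenylphenol; 17 2,4-bis(tert-butyldimethylsilyloxy)benzoyl chloride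
Product: 18 6-[2-(tert-butyldimethylsilyloxy)ethyl]-3-methoxy-2-prenylphenyl 2,4-bis(tert-butyldimethylsilyloxy)benzoate
Conditions: 17 (1.3 equiv), Et3N (2 equiv), DMAP (0.2 equiv), CH2Cl2, 0 °C → rt
Reagents that add atoms: none
Why: DMAP-catalysed O-acylation through the acylpyridinium ion is the usual answer to a 2,6-disubstituted phenol, and the aroyl group both masks the oxidation-sensitive phenol and places the future C2 next to it.

**Step 8**
Reactants: 18 6-[2-(tert-butyldimethylsilyloxy)ethyl]-3-methoxy-2-prenylphenyl 2,4-bis(tert-butyldimethylsilyloxy)benzoate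
Product: 19 6-(2-hydroxyethyl)-3-methoxy-2-prenylphenyl 2,4-bis(tert-butyldimethylsilyloxy)benzoate
Conditions: CSA (0.1 equiv), MeOH/CH2Cl2 1:1, 0 °C; solid NaHCO3 quench
Reagents that add atoms: none
Why: Acid-catalysed methanolysis of silyl ethers cleaves a primary alkyl TBS ether far faster than the less basic aryl TBS ethers, and the low temperature together with the doubly ortho-hindered ester should hold back acyl migration.

**Step 9**
Reactants: 19 6-(2-hydroxyethyl)-3-methoxy-2-prenylphenyl 2,4-bis(tert-butyldimethylsilyloxy)benzoate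
Product: 20 2-{2-[2,4-bis(tert-butyldimethylsilyloxy)benzoyloxy]-4-methoxy-3-prenylphenyl}acetic acid
Conditions: TEMPO (0.2 equiv), PhI(OAc)2 (2.4 equiv), CH2Cl2/H2O 2:1, rt
Reagents that add atoms: water O
Why: The TEMPO/PhI(OAc)2 oxoammonium oxidation takes a primary alcohol through the aldehyde hydrate to the acid without any chlorine species, so the prenyl alkene and the electron-rich rings should remain untouched.

**Step 10**
Reactants: 20 2-{2-[2,4-bis(tert-butyldimethylsilyloxy)benzoyloxy]-4-methoxy-3-prenylphenyl}acetic acid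
Product: 21 methyl 2-{2-[2,4-bis(tert-butyldimethylsilyloxy)benzoyloxy]-4-methoxy-3-prenylphenyl}acetate
Conditions: TMSCHN2 (1.3 equiv), toluene/MeOH 4:1, 0 °C
Reagents that add atoms: (trimethylsilyl)diazomethane C[Si](C)(C)C=[N+]=[N-]
Why: Methyl esterification with (trimethylsilyl)diazomethane in methanol is neutral and fast, so neither the aryl ester nor the aryl silyl ethers are put at risk.

**Step 11**
Reactants: 21 methyl 2-{2-[2,4-bis(tert-butyldimethylsilyloxy)benzoyloxy]-4-methoxy-3-prenylphenyl}acetate
Product: 22 methyl 3-[2,4-bis(tert-butyldimethylsilyloxy)phenyl]-2-(2-hydroxy-4-methoxy-3-prenylphenyl)-3-oxopropanoate (racemic, labile centre; in equilibrium with its enol and cyclic hemiketal; used crude)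
Conditions: LiHMDS (2.2 equiv), THF, –78 → 0 °C; AcOH (2.5 equiv), –78 °C, aqueous work-up
Reagents that add atoms: none
Why: In this Baker–Venkataraman-type O→C acyl transfer (an intramolecular Claisen condensation) the arylacetate enolate attacks the neighbouring aryl ester carbonyl in a 5-exo-trig manner, forming C2–C3 with expulsion of the phenoxide, and the second equivalent of base stores the product as its stable enolate.

**Step 12**
Reactants: 22 methyl 3-[2,4-bis(tert-butyldimethylsilyloxy)phenyl]-2-(2-hydroxy-4-methoxy-3-prenylphenyl)-3-oxopropanoate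
Product: 23 methyl 2-[2,4-bis(tert-butyldimethylsilyloxy)phenyl]-6-methoxy-7-prenylbenzofuran-3-carboxylate
Conditions: PPTS (0.2 equiv), 3 Å MS, toluene, 60 °C
Reagents that add atoms: none
Why: Acid-catalysed cyclodehydration closes the furan ring by 5-exo-trig hemiketalisation of the phenol onto the aryl ketone (O1–C2) and irreversible loss of water through an oxocarbenium ion stabilised by the dioxygenated aryl group, while PPTS is too weak to protonate the prenyl alkene or cleave aryl TBS ethers, and 3 Å sieves bind water but not methanol, so lactonisation onto the ester is not driven.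

**Step 13**
Reactants: 23 methyl 2-[2,4-bis(tert-butyldimethylsilyloxy)phenyl]-6-methoxy-7-prenylbenzofuran-3-carboxylate
Product: 24 {2-[2,4-bis(tert-butyldimethylsilyloxy)phenyl]-6-methoxy-7-prenylbenzofuran-3-yl}methanol
Conditions: DIBAL-H (3 equiv), CH2Cl2, –78 → –20 °C; aq. Rochelle salt
Reagents that add atoms: none
Why: Full DIBAL-H reduction of the conjugated ester to the primary alcohol is more dependable than a partial reduction, and it is placed before desilylation because a free 2′-OH would lactonise onto the ester to give a coumestan.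

**Step 14**
Reactants: 24 {2-[2,4-bis(tert-butyldimethylsilyloxy)phenyl]-6-methoxy-7-prenylbenzofuran-3-yl}methanol
Product: 25 2-[2,4-bis(tert-butyldimethylsilyloxy)phenyl]-6-methoxy-7-prenylbenzofuran-3-carbaldehyde
Conditions: activated MnO2 (15 equiv), CH2Cl2, rt
Reagents that add atoms: none
Why: MnO2 oxidation is selective for benzylic-type (here heteroarylmethyl) alcohols, stops at the aldehyde and leaves the isolated trisubstituted alkene alone.

**Step 15**
Reactants: 25 2-[2,4-bis(tert-butyldimethylsilyloxy)phenyl]-6-methoxy-7-prenylbenzofuran-3-carbaldehyde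
Product: 26 erypoegin F, 2-(2,4-dihydroxyphenyl)-6-methoxy-7-prenylbenzofuran-3-carbaldehyde
Conditions: TBAF (2.2 equiv), AcOH (2.4 equiv), THF, 0 °C
Reagents that add atoms: none
Why: Fluoride-induced desilylation of aryl silyl ethers is very fast, and the acetic acid buffer keeps the liberated phenoxides from condensing with the aldehyde.

**Compound list**
1 | 3-(tert-butyldimethylsilyloxy)propanal | CC(C)(C)[Si](C)(C)OCCC=O | starting material
2 | 1-(triphenylphosphoranylidene)propan-2-one | CC(=O)C=P(c1ccccc1)(c1ccccc1)c1ccccc1 | starting material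
3 | (E)-6-(tert-butyldimethylsilyloxy)hex-3-en-2-one | CC(=O)/C=C/CCO[Si](C)(C)C(C)(C)C | intermediate
4 | (E)-8-(tert-butyldimethylsilyloxy)-1,1,1-trifluorooct-5-ene-2,4-dione | O=C(CC(=O)/C=C/CCO[Si](C)(C)C(C)(C)C)C(F)(F)F | intermediate
5 | (E)-6-(tert-butyldimethylsilyloxy)-1-diazohex-3-en-2-one | [N-]=[N+]=CC(=O)/C=C/CCO[Si](C)(C)C(C)(C)C | intermediate
6 | chloroacetaldehyde dimethyl acetal | COC(CCl)OC | starting material
7 | prenyl bromide | CC(C)=CCBr | starting material
8 | sodium methoxyacetylide | [Na+].[C-]#COC | intermediate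
9 | 1-methoxy-5-methylhex-4-en-1-yne | COC#CCC=C(C)C | intermediate
10 | (E)-6-(tert-butyldimethylsilyloxy)hexa-1,3-dien-1-one (vinylketene) | O=C=C/C=C/CCO[Si](C)(C)C(C)(C)C | intermediate
11 | 4-[(E)-4-(tert-butyldimethylsilyloxy)but-1-enyl]-3-methoxy-2-prenylcyclobut-2-en-1-one (racemic) | O=C1C(CC=C(C)C)=C(OC)C1/C=C/CCO[Si](C)(C)C(C)(C)C | intermediate
12 | dienylketene, 8-(tert-butyldimethylsilyloxy)-3-methoxy-2-prenylocta-1,3,5-trien-1-one, ketene carbon and butenyl arm cis on C3=C4, C5=C6 E | O=C=C(CC=C(C)C)/C(OC)=C\C=C\CCO[Si](C)(C)C(C)(C)C | intermediate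
13 | 6-[2-(tert-butyldimethylsilyloxy)ethyl]-3-methoxy-2-prenylcyclohexa-2,4-dien-1-one (racemic) | O=C1C(CC=C(C)C)=C(OC)C=CC1CCO[Si](C)(C)C(C)(C)C | intermediate
14 | 6-[2-(tert-butyldimethylsilyloxy)ethyl]-3-methoxy-2-prenylphenol | CC(C)=CCc1c(O)c(CCO[Si](C)(C)C(C)(C)C)ccc1OC | intermediate
15 | 2,4-dihydroxybenzoic acid | OC(=O)c1ccc(O)cc1O | starting material
16 | tert-butyldimethylsilyl 2,4-bis(tert-butyldimethylsilyloxy)benzoate | CC(C)(C)[Si](C)(C)OC(=O)c1ccc(O[Si](C)(C)C(C)(C)C)cc1O[Si](C)(C)C(C)(C)C | intermediate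
17 | 2,4-bis(tert-butyldimethylsilyloxy)benzoyl chloride | O=C(Cl)c1ccc(O[Si](C)(C)C(C)(C)C)cc1O[Si](C)(C)C(C)(C)C | intermediate
18 | 6-[2-(tert-butyldimethylsilyloxy)ethyl]-3-methoxy-2-prenylphenyl 2,4-bis(tert-butyldimethylsilyloxy)benzoate | CC(C)=CCc1c(OC)ccc(CCO[Si](C)(C)C(C)(C)C)c1OC(=O)c1ccc(O[Si](C)(C)C(C)(C)C)cc1O[Si](C)(C)C(C)(C)C | intermediate
19 | 6-(2-hydroxyethyl)-3-methoxy-2-prenylphenyl 2,4-bis(tert-butyldimethylsilyloxy)benzoate | CC(C)=CCc1c(OC)ccc(CCO)c1OC(=O)c1ccc(O[Si](C)(C)C(C)(C)C)cc1O[Si](C)(C)C(C)(C)C | intermediate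
20 | 2-{2-[2,4-bis(tert-butyldimethylsilyloxy)benzoyloxy]-4-methoxy-3-prenylphenyl}acetic acid | CC(C)=CCc1c(OC)ccc(CC(=O)O)c1OC(=O)c1ccc(O[Si](C)(C)C(C)(C)C)cc1O[Si](C)(C)C(C)(C)C | intermediate
21 | methyl 2-{2-[2,4-bis(tert-butyldimethylsilyloxy)benzoyloxy]-4-methoxy-3-prenylphenyl}acetate | COC(=O)Cc1ccc(OC)c(CC=C(C)C)c1OC(=O)c1ccc(O[Si](C)(C)C(C)(C)C)cc1O[Si](C)(C)C(C)(C)C | intermediate
22 | methyl 3-[2,4-bis(tert-butyldimethylsilyloxy)phenyl]-2-(2-hydroxy-4-methoxy-3-prenylphenyl)-3-oxopropanoate (racemic, labile) | COC(=O)C(C(=O)c1ccc(O[Si](C)(C)C(C)(C)C)cc1O[Si](C)(C)C(C)(C)C)c1ccc(OC)c(CC=C(C)C)c1O | intermediate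
23 | methyl 2-[2,4-bis(tert-butyldimethylsilyloxy)phenyl]-6-methoxy-7-prenylbenzofuran-3-carboxylate | COC(=O)c1c(-c2ccc(O[Si](C)(C)C(C)(C)C)cc2O[Si](C)(C)C(C)(C)C)oc2c(CC=C(C)C)c(OC)ccc12 | intermediate
24 | {2-[2,4-bis(tert-butyldimethylsilyloxy)phenyl]-6-methoxy-7-prenylbenzofuran-3-yl}methanol | OCc1c(-c2ccc(O[Si](C)(C)C(C)(C)C)cc2O[Si](C)(C)C(C)(C)C)oc2c(CC=C(C)C)c(OC)ccc12 | intermediate
25 | 2-[2,4-bis(tert-butyldimethylsilyloxy)phenyl]-6-methoxy-7-prenylbenzofuran-3-carbaldehyde | O=Cc1c(-c2ccc(O[Si](C)(C)C(C)(C)C)cc2O[Si](C)(C)C(C)(C)C)oc2c(CC=C(C)C)c(OC)ccc12 | intermediate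
26 | erypoegin F | COc1ccc2c(C=O)c(-c3ccc(O)cc3O)oc2c1CC=C(C)C | target

**Step count**
Total steps: 15. Longest linear sequence: 12 (steps 1, 2, 4 and 7–15).

**Steps most likely to fail**

Step 4.
- What may go wrong: light-driven E→Z isomerisation of the enone or of the vinylketene, after which a Z-ketene escapes by a 1,5-hydrogen shift. The freshly formed phenol may be acylated by the ketene. The cyclobutenone and the product may undergo secondary photolysis. Acid traces may hydrate the ynol ether.
- Fallback: it keeps the vinylketene/ynol ether union but makes the ketene thermally from an acid chloride, without light or a diazo compound. It sets out from 9 and comes back at 21.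
- Commercial (E)-hex-3-enedioic acid F1 is half-esterified (MeOH, cat. H2SO4, separation from diacid and diester) to (E)-6-methoxy-6-oxohex-3-enoic acid F2.
- (COCl)2/cat. DMF converts this into methyl (E)-6-chloro-6-oxohex-3-enoate F3.
- Slow addition of F3 to 9 and Et3N in Et2O/MeCN at rt causes 1,2-dehydrochlorination with retention of the E-alkene, giving methyl (E)-6-oxohexa-3,5-dienoate F4.
- The ynol ether traps F4 as methyl (E)-4-(2-methoxy-4-oxo-3-prenylcyclobut-2-en-1-yl)but-3-enoate F5.
- After the ammonium salt is filtered off, heating in toluene at 80–110 °C should bring about ring opening, 6π closure and tautomerisation to methyl 2-(2-hydroxy-4-methoxy-3-prenylphenyl)acetate F6.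
- The ester arm is admissible here because no amide base and no diazo-transfer reagent meets its activated methylene.
- Aroylation of F6 with 17 under the conditions of step 7 gives 21, so steps 7–10 are replaced.

Step 11.
- What may go wrong: attack on a hindered, electron-rich aroyl carbonyl may be slow. Under the strongly basic conditions the 2′-silyl group may migrate to the phenoxide or the enolate, and the freed 2′-oxygen would then lactonise onto the methyl ester. Intermolecular Claisen condensation may compete.
- Fallback: it replaces the lithium ester enolate by soft enolisation of a thioester and changes the redox endgame. It sets out from 20 and comes back at 25.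
- Acid 20 is coupled with ethanethiol (EDC, cat. DMAP, CH2Cl2) to S-ethyl 2-{2-[2,4-bis(tert-butyldimethylsilyloxy)benzoyloxy]-4-methoxy-3-prenylphenyl}ethanethioate F7.
- MgBr2·OEt2 and i-Pr2NEt in CH2Cl2 at rt form the magnesium enolate and activate the aryl ester by chelation. The acyl transfer should then give S-ethyl 3-[2,4-bis(tert-butyldimethylsilyloxy)phenyl]-2-(2-hydroxy-4-methoxy-3-prenylphenyl)-3-oxopropanethioate F8.
- PPTS in toluene closes this to S-ethyl 2-[2,4-bis(tert-butyldimethylsilyloxy)phenyl]-6-methoxy-7-prenylbenzofuran-3-carbothioate F9.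
- Fukuyama reduction (Et3SiH, Pd/C, acetone, rt) takes F9 directly to aldehyde 25, so steps 13 and 14 drop out.

Step 8.
- What may go wrong: the aroyl group may migrate from the phenol oxygen to the liberated primary alcohol, and the aryl silyl ethers may be partly lost during the acid methanolysis.
- Fallback: it adjusts the oxidation level before any aroyl or aryl silyl group is present, under an orthogonal phenol protecting group. It sets out from 14 and comes back at 21.
- Phenol 14 is allylated (allyl bromide, K2CO3, DMF) to 2-(allyloxy)-1-[2-(tert-butyldimethylsilyloxy)ethyl]-4-methoxy-3-prenylbenzene F10.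
- TBAF then removes the only silyl group to give 2-[2-(allyloxy)-4-methoxy-3-prenylphenyl]ethanol F11.
- TEMPO/PhI(OAc)2 in CH2Cl2/H2O gives 2-[2-(allyloxy)-4-methoxy-3-prenylphenyl]acetic acid F12.
- TMSCHN2 gives methyl 2-[2-(allyloxy)-4-methoxy-3-prenylphenyl]acetate F13.
- Pd(PPh3)4/morpholine transfers the allyl group and leaves the prenyl group alone, releasing methyl 2-(2-hydroxy-4-methoxy-3-prenylphenyl)acetate F6.
- F6 is aroylated with 17 as in step 7 to give 21.

**Further compounds**
F1 | step 4 | (E)-hex-3-enedioic acid (commercial) | OC(=O)C/C=C/CC(=O)O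
F2 | step 4 | (E)-6-methoxy-6-oxohex-3-enoic acid | COC(=O)C/C=C/CC(=O)O
F3 | step 4 | methyl (E)-6-chloro-6-oxohex-3-enoate | COC(=O)C/C=C/CC(=O)Cl
F4 | step 4 | methyl (E)-6-oxohexa-3,5-dienoate (vinylketene) | COC(=O)C/C=C/C=C=O
F5 | step 4 | methyl (E)-4-(2-methoxy-4-oxo-3-prenylcyclobut-2-en-1-yl)but-3-enoate (racemic) | COC(=O)C/C=C/C1C(=O)C(CC=C(C)C)=C1OC
F6 | step 4 | methyl 2-(2-hydroxy-4-methoxy-3-prenylphenyl)acetate | COC(=O)Cc1ccc(OC)c(CC=C(C)C)c1O
F7 | step 11 | S-ethyl 2-{2-[2,4-bis(tert-butyldimethylsilyloxy)benzoyloxy]-4-methoxy-3-prenylphenyl}ethanethioate | CCSC(=O)Cc1ccc(OC)c(CC=C(C)C)c1OC(=O)c1ccc(O[Si](C)(C)C(C)(C)C)cc1O[Si](C)(C)C(C)(C)C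
F8 | step 11 | S-ethyl 3-[2,4-bis(tert-butyldimethylsilyloxy)phenyl]-2-(2-hydroxy-4-methoxy-3-prenylphenyl)-3-oxopropanethioate (racemic, labile) | CCSC(=O)C(C(=O)c1ccc(O[Si](C)(C)C(C)(C)C)cc1O[Si](C)(C)C(C)(C)C)c1ccc(OC)c(CC=C(C)C)c1O
F9 | step 11 | S-ethyl 2-[2,4-bis(tert-butyldimethylsilyloxy)phenyl]-6-methoxy-7-prenylbenzofuran-3-carbothioate | CCSC(=O)c1c(-c2ccc(O[Si](C)(C)C(C)(C)C)cc2O[Si](C)(C)C(C)(C)C)oc2c(CC=C(C)C)c(OC)ccc12
F10 | step 8 | 2-(allyloxy)-1-[2-(tert-butyldimethylsilyloxy)ethyl]-4-methoxy-3-prenylbenzene | C=CCOc1c(CCO[Si](C)(C)C(C)(C)C)ccc(OC)c1CC=C(C)C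
F11 | step 8 | 2-[2-(allyloxy)-4-methoxy-3-prenylphenyl]ethanol | C=CCOc1c(CCO)ccc(OC)c1CC=C(C)C
F12 | step 8 | 2-[2-(allyloxy)-4-methoxy-3-prenylphenyl]acetic acid | C=CCOc1c(CC(=O)O)ccc(OC)c1CC=C(C)C
F13 | step 8 | methyl 2-[2-(allyloxy)-4-methoxy-3-prenylphenyl]acetate | C=CCOc1c(CC(=O)OC)ccc(OC)c1CC=C(C)C
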